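**Strategy.** The diaryl cyclopentenone (ring A, C1–C5) is traced back to the six-membered ring of a terphenyl-derived o-quinone monoketal. Enantioselective 1,2-alkynylation of its ketone installs the enyne, and one operation then turns the resulting enynyl cyclohexadienol 15 (methyl dienol ether plus dimethyl ketal) into the diquinane: gold-catalysed 5-endo-dig attack of the dienol-ether terminus on the alkyne closes ring B as a bicyclo[3.2.1]octadienone, and unmasking the bridging ketone triggers an α-ketol 1,2-acyl shift that expels the carbinol carbon from the six-membered ring. The step exploits the tertiary alcohol at ring-fusion carbon C1 flanked by the C2 and C8 ketones, the signature of an acyloin shift; the bridged precursor enforces the cis fusion and relays chirality from the alkynylation.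

Key step: step 10

Remark: the target is numbered as a bicyclo[3.3.0]octane (C1 ring-fusion carbinol, C2 and C8 ketones, C5 ring-fusion CH; ring A = C1–C5, ring B = C1, C5–C8); its SMILES encodes the cis-fused (1S,5S) isomer, and this is the isomer made.

Step 1
Reactants: 1 4-bromo-2,6-dimethoxyphenol
Product: 2 2-(benzyloxy)-5-bromo-1,3-dimethoxybenzene
Conditions: BnBr, K2CO3, DMF, 23 °C
Reagents that add atoms: benzyl bromide BrCc1ccccc1
Why: Williamson ether synthesis on the phenoxide masks the easily oxidised phenol during the iodination and the two cross-couplings, and the benzyl group can later be removed without touching the methyl ethers.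

Step 2
Reactants: 2 2-(benzyloxy)-5-bromo-1,3-dimethoxybenzene
Product: 3 2-(benzyloxy)-5-bromo-4-iodo-1,3-dimethoxybenzene
Conditions: NIS (1.0 equiv), TFA (0.3 equiv), MeCN, 23 °C
Reagents that add atoms: N-iodosuccinimide O=C1CCC(=O)N1I
Why: Electrophilic aromatic iodination; the two free positions are equivalent by symmetry and each is ortho to one methoxy group and para to the other, so one equivalent of reagent should give a single ortho-bromo-iodo arene.

Step 3
Reactants: 3 2-(benzyloxy)-5-bromo-4-iodo-1,3-dimethoxybenzene; 4 3,4,5-trimethoxyphenylboronic acid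
Product: 5 3-(benzyloxy)-6-bromo-2,3',4,4',5'-pentamethoxy-1,1'-biphenyl
Conditions: Pd(PPh3)4 (5 mol %), Na2CO3 (2 M aq.), DME, 80 °C
Reagents that add atoms: none
Why: Suzuki–Miyaura coupling that is chemoselective because zerovalent palladium inserts into the C–I bond much faster than into the C–Br bond, which places the trimethoxyphenyl ring next to a methoxy group.

Step 4
Reactants: 5 3-(benzyloxy)-6-bromo-2,3',4,4',5'-pentamethoxy-1,1'-biphenyl; 6 3,5-dimethoxyphenylboronic acid
Product: 7 2-(benzyloxy)-5-(3,5-dimethoxyphenyl)-1,3-dimethoxy-4-(3,4,5-trimethoxyphenyl)benzene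
Conditions: Pd(OAc)2 (5 mol %), SPhos (10 mol %), K3PO4, toluene/H2O (10:1), 100 °C
Reagents that add atoms: none
Why: Second Suzuki–Miyaura coupling at the remaining ortho-substituted aryl bromide, for which a bulky electron-rich biarylphosphine is the standard choice.

Step 5
Reactants: 7 2-(benzyloxy)-5-(3,5-dimethoxyphenyl)-1,3-dimethoxy-4-(3,4,5-trimethoxyphenyl)benzene
Product: 8 4-(3,5-dimethoxyphenyl)-2,6-dimethoxy-3-(3,4,5-trimethoxyphenyl)phenol
Conditions: H2 (1 atm), Pd/C (10 wt %), EtOAc/MeOH, 23 °C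
Reagents that add atoms: none
Why: Hydrogenolysis of the benzyl aryl ether, the only reducible function present, frees the phenol needed for dearomatisation.

Step 6
Reactants: 8 4-(3,5-dimethoxyphenyl)-2,6-dimethoxy-3-(3,4,5-trimethoxyphenyl)phenol
Product: 9 4-(3,5-dimethoxyphenyl)-2,6,6-trimethoxy-3-(3,4,5-trimethoxyphenyl)cyclohexa-2,4-dien-1-one
Conditions: PhI(OAc)2 (1.1 equiv), MeOH, 0 °C
Reagents that add atoms: methanol CO
Why: Oxidative dearomatisation of a 2-methoxyphenol by a trivalent iodine reagent in methanol gives the o-quinone monoketal; methanol should attack the methoxy-bearing ortho carbon next to the ring CH (C6 of 8) and not the one shielded by the trimethoxyphenyl group, and the two aryl groups on the diene should suppress Diels–Alder dimerisation.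

Step 7
Reactants: 10 3,5-dimethoxybenzaldehyde; 11 diethyl [3-(trimethylsilyl)prop-2-yn-1-yl]phosphonate
Product: 12 [(3E)-4-(3,5-dimethoxyphenyl)but-3-en-1-yn-1-yl]trimethylsilane
Conditions: LiHMDS, THF, −78 → 0 °C
Reagents that add atoms: none
Why: Horner–Wadsworth–Emmons olefination with a propargylic phosphonate anion, which is E-selective with aromatic aldehydes.

Step 8
Reactants: 12 [(3E)-4-(3,5-dimethoxyphenyl)but-3-en-1-yn-1-yl]trimethylsilane
Product: 13 1-[(1E)-but-1-en-3-yn-1-yl]-3,5-dimethoxybenzene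
Conditions: K2CO3 (0.2 equiv), MeOH, 23 °C
Reagents that add atoms: none
Why: Base-catalysed methanolysis of the alkynyl C–Si bond (protodesilylation) frees the terminal alkyne without touching the E alkene.

Step 9
Reactants: 9 4-(3,5-dimethoxyphenyl)-2,6,6-trimethoxy-3-(3,4,5-trimethoxyphenyl)cyclohexa-2,4-dien-1-one; 13 1-[(1E)-but-1-en-3-yn-1-yl]-3,5-dimethoxybenzene
Product: 15 (1S)-4-(3,5-dimethoxyphenyl)-1-[(3E)-4-(3,5-dimethoxyphenyl)but-3-en-1-yn-1-yl]-2,6,6-trimethoxy-3-(3,4,5-trimethoxyphenyl)cyclohexa-2,4-dien-1-ol, via alkynyl(methyl)zinc 14 (not isolated)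
Conditions: 13 (3 equiv), Me2Zn (3 equiv), trans-N,N'-bis(3,5-di-tert-butylsalicylidene)-1,2-cyclohexanediamine (0.2 equiv, whichever antipode delivers the (S)-alcohol, fixed after a pilot run), toluene, 23 °C; then 9; aq. NH4Cl
Reagents that add atoms: none
Why: Enantioselective 1,2-addition of an alkynylzinc to a ketone, catalysed by a chiral Zn(salen) complex formed in the flask; the carbonyl is the only electrophilic site because its neighbours are a ketal carbon and an enol-ether carbon, and the ligand sets the (S) configuration of carbinol C1, the single stereocentre from which both stereocentres of the target derive.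

Step 10
Reactants: 15 (1S)-4-(3,5-dimethoxyphenyl)-1-[(3E)-4-(3,5-dimethoxyphenyl)but-3-en-1-yn-1-yl]-2,6,6-trimethoxy-3-(3,4,5-trimethoxyphenyl)cyclohexa-2,4-dien-1-ol
Product: 18 (1S,5S)-4-(3,5-dimethoxyphenyl)-6-[(E)-2-(3,5-dimethoxyphenyl)ethenyl]-1-hydroxy-3-(3,4,5-trimethoxyphenyl)bicyclo[3.3.0]octa-3,6-diene-2,8-dione, via bicyclo[3.2.1]octadienone ketal 16 (not isolated), via bridged hydroxy diketone 17 (not isolated)
Conditions: [(t-Bu2(2-biphenylyl)P)Au(NCMe)]SbF6 (5 mol %), CH2Cl2, H2O (2 equiv), 23 °C; then Sc(OTf)3 (0.2 equiv), MeCN/H2O (10:1), 40 °C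
Reagents that add atoms: water O
Why: Proposed new method: cationic monovalent gold activates the alkyne of 15 and the unsubstituted terminus C5 of the 1-methoxydiene (C2=C3–C4=C5) attacks its distal carbon, after which protodeauration and hydrolysis of the conjugated oxocarbenium ion give the C2 enone of bicyclo[3.2.1]octadienone 16, and Sc(OTf)3/water then hydrolyses the bridging ketal to the bridgehead α-hydroxy-β-diketone 17. In 17 the C1–C2 acyl bond is aligned with the π* orbital of the strained C8 ketone, so a Lewis-acid-templated α-ketol (acyloin) 1,2-acyl shift moves C2 from C1 to C8, which contracts the six-membered ring C1–C2–C3–C4–C5–C8 to ring A of 18 (C8 of 17 becomes the carbinol C1 of 18 and the expelled carbinol carbon C1 of 17 becomes the C8 ketone of ring B). The closest known reactions are the gold-catalysed 5-endo-dig Conia-ene-type carbocyclisation of silyl enol ethers onto alkynes, extended here to the δ-carbon of a methyl dienol ether in the manner of vinylogous Mukaiyama additions, and the acyloin ring contraction of cyclic 2-hydroxy-1,3-diketones to 2-acyl-2-hydroxycyclopentenones (humulone to isohumulone type). Ring B is closed in the 5-endo-dig mode (as the two-carbon bridge of 16), whereas ring A is not closed but arises by 1,2-shift ring contraction of the former six-membered carbocycle. The C5 stereocentre is dictated by the carbinol centre of 15, since the tethered alkyne can reach C5 only on its own face, and the C1 carbinol of 18 is fixed by the suprafacial shift inside the bridged frame, which can deliver only the cis-fused (1S,5S) bicycle. The step needs attack through C5 and not through the aryl-bearing enol-ether β-carbon C3, which sterics and the formation of the conjugated oxocarbenium ion should secure, and acyl instead of vinyl migration, which thermodynamics should secure because all α-ketol isomers interconvert and only the acyl shift leads to the unstrained, doubly conjugated diquinane.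

Step 11
Reactants: 18 (1S,5S)-4-(3,5-dimethoxyphenyl)-6-[(E)-2-(3,5-dimethoxyphenyl)ethenyl]-1-hydroxy-3-(3,4,5-trimethoxyphenyl)bicyclo[3.3.0]octa-3,6-diene-2,8-dione
Product: 19 (1S,5S)-4-(3,5-dihydroxyphenyl)-6-[(E)-2-(3,5-dihydroxyphenyl)ethenyl]-1-hydroxy-3-(3,4,5-trihydroxyphenyl)bicyclo[3.3.0]octa-3,6-diene-2,8-dione (CNP0306657.1)
Conditions: BBr3 (15 equiv), CH2Cl2, −78 → 0 °C; then H2O
Reagents that add atoms: none
Why: Lewis-acid ether cleavage (boron tribromide demethylation) of the seven aryl methyl ethers; the tertiary alcohol should not ionise because its carbon carries two acyl groups, and neither stereocentre is touched.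

**Compound list**

1 | 4-bromo-2,6-dimethoxyphenol | COc1cc(Br)cc(OC)c1O | starting material
2 | 2-(benzyloxy)-5-bromo-1,3-dimethoxybenzene | COc1cc(Br)cc(OC)c1OCc1ccccc1 | intermediate
3 | 2-(benzyloxy)-5-bromo-4-iodo-1,3-dimethoxybenzene | COc1cc(Br)c(I)c(OC)c1OCc1ccccc1 | intermediate
4 | 3,4,5-trimethoxyphenylboronic acid | COc1cc(B(O)O)cc(OC)c1OC | starting material
5 | 3-(benzyloxy)-6-bromo-2,3',4,4',5'-pentamethoxy-1,1'-biphenyl | COc1cc(Br)c(-c2cc(OC)c(OC)c(OC)c2)c(OC)c1OCc1ccccc1 | intermediate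
6 | 3,5-dimethoxyphenylboronic acid | COc1cc(OC)cc(B(O)O)c1 | starting material
7 | 2-(benzyloxy)-5-(3,5-dimethoxyphenyl)-1,3-dimethoxy-4-(3,4,5-trimethoxyphenyl)benzene | COc1cc(-c2cc(OC)cc(OC)c2)c(-c2cc(OC)c(OC)c(OC)c2)c(OC)c1OCc1ccccc1 | intermediate
8 | 4-(3,5-dimethoxyphenyl)-2,6-dimethoxy-3-(3,4,5-trimethoxyphenyl)phenol | COc1cc(-c2cc(OC)cc(OC)c2)c(-c2cc(OC)c(OC)c(OC)c2)c(OC)c1O | intermediate
9 | 4-(3,5-dimethoxyphenyl)-2,6,6-trimethoxy-3-(3,4,5-trimethoxyphenyl)cyclohexa-2,4-dien-1-one | COC1=C(c2cc(OC)c(OC)c(OC)c2)C(c2cc(OC)cc(OC)c2)=CC(OC)(OC)C1=O | intermediate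
10 | 3,5-dimethoxybenzaldehyde | COc1cc(C=O)cc(OC)c1 | starting material
11 | diethyl [3-(trimethylsilyl)prop-2-yn-1-yl]phosphonate | CCOP(=O)(CC#C[Si](C)(C)C)OCC | starting material
12 | [(3E)-4-(3,5-dimethoxyphenyl)but-3-en-1-yn-1-yl]trimethylsilane | COc1cc(/C=C/C#C[Si](C)(C)C)cc(OC)c1 | intermediate
13 | 1-[(1E)-but-1-en-3-yn-1-yl]-3,5-dimethoxybenzene | COc1cc(/C=C/C#C)cc(OC)c1 | intermediate
14 | [(3E)-4-(3,5-dimethoxyphenyl)but-3-en-1-yn-1-yl](methyl)zinc | C[Zn]C#C/C=C/c1cc(OC)cc(OC)c1 | intermediate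
15 | (1S)-4-(3,5-dimethoxyphenyl)-1-[(3E)-4-(3,5-dimethoxyphenyl)but-3-en-1-yn-1-yl]-2,6,6-trimethoxy-3-(3,4,5-trimethoxyphenyl)cyclohexa-2,4-dien-1-ol | COC1=C(c2cc(OC)c(OC)c(OC)c2)C(c2cc(OC)cc(OC)c2)=CC(OC)(OC)[C@]1(O)C#C/C=C/c1cc(OC)cc(OC)c1 | intermediate
16 | (1S,5S)-4-(3,5-dimethoxyphenyl)-6-[(E)-2-(3,5-dimethoxyphenyl)ethenyl]-1-hydroxy-8,8-dimethoxy-3-(3,4,5-trimethoxyphenyl)bicyclo[3.2.1]octa-3,6-dien-2-one | O[C@@]12C=C(/C=C/c3cc(OC)cc(OC)c3)[C@@H](C(c3cc(OC)cc(OC)c3)=C(c3cc(OC)c(OC)c(OC)c3)C1=O)C2(OC)OC | intermediate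
17 | (1R,5S)-4-(3,5-dimethoxyphenyl)-6-[(E)-2-(3,5-dimethoxyphenyl)ethenyl]-1-hydroxy-3-(3,4,5-trimethoxyphenyl)bicyclo[3.2.1]octa-3,6-diene-2,8-dione | O[C@@]12C=C(/C=C/c3cc(OC)cc(OC)c3)[C@@H](C(c3cc(OC)cc(OC)c3)=C(c3cc(OC)c(OC)c(OC)c3)C1=O)C2=O | intermediate
18 | (1S,5S)-4-(3,5-dimethoxyphenyl)-6-[(E)-2-(3,5-dimethoxyphenyl)ethenyl]-1-hydroxy-3-(3,4,5-trimethoxyphenyl)bicyclo[3.3.0]octa-3,6-diene-2,8-dione | O=C1C=C(/C=C/c2cc(OC)cc(OC)c2)[C@H]2C(c3cc(OC)cc(OC)c3)=C(c3cc(OC)c(OC)c(OC)c3)C(=O)[C@@]12O | intermediate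
19 | (1S,5S)-4-(3,5-dihydroxyphenyl)-6-[(E)-2-(3,5-dihydroxyphenyl)ethenyl]-1-hydroxy-3-(3,4,5-trihydroxyphenyl)bicyclo[3.3.0]octa-3,6-diene-2,8-dione | O=C1C=C(/C=C/c2cc(O)cc(O)c2)[C@H]2C(c3cc(O)cc(O)c3)=C(c3cc(O)c(O)c(O)c3)C(=O)[C@@]12O | target

**Step count and risks**

Total step count: 11. Longest linear sequence: 9 steps (steps 1, 2, 3, 4, 5, 6, 9, 10, 11).

Most likely to fail, in order:

Step 10 (bears the label). The dienol ether may be protonated or hydrolysed before it cyclises, a ketal oxygen or C3 may attack the gold-activated alkyne in place of C5, or the strained β-diketone may undergo hydrolytic C–C cleavage while the ketal is unmasked. The fallback uses established reactions only and sets out from 15. Mild aqueous acid (PPTS, acetone/H2O, 23 °C) should hydrolyse the enol ether and the allylic ketal to (2R)-5-(3,5-dimethoxyphenyl)-2-[(3E)-4-(3,5-dimethoxyphenyl)but-3-en-1-yn-1-yl]-2-hydroxy-4-(3,4,5-trimethoxyphenyl)cyclohex-4-ene-1,3-dione F1. TMSOTf/Et3N (CH2Cl2, −78 → 0 °C) should silylate the tertiary alcohol and form the silyl dienol ether, giving (6R)-3-(3,5-dimethoxyphenyl)-6-[(3E)-4-(3,5-dimethoxyphenyl)but-3-en-1-yn-1-yl]-2-(3,4,5-trimethoxyphenyl)-5,6-bis(trimethylsilyloxy)cyclohexa-2,4-dien-1-one F2. The known gold-catalysed 5-endo-dig carbocyclisation of a silyl enol ether onto an alkyne (Ph3PAuCl/AgBF4, CH2Cl2/MeOH, 23 °C) should then give (1R,5S)-4-(3,5-dimethoxyphenyl)-6-[(E)-2-(3,5-dimethoxyphenyl)ethenyl]-3-(3,4,5-trimethoxyphenyl)-1-(trimethylsilyloxy)bicyclo[3.2.1]octa-3,6-diene-2,8-dione F3. Sc(OTf)3 in MeCN/H2O removes the silyl group to give 17, which contracts by the α-ketol shift to 18, where the route is rejoined.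

Step 9. Facial discrimination may be insufficient, the carbonyl flanked by two fully substituted carbons may not turn over, or the Lewis acid may ionise the ketal. The fallback sets out from 9. Deprotonation of 13 with n-BuLi (THF, −78 °C) gives lithium (3E)-4-(3,5-dimethoxyphenyl)but-3-en-1-yn-1-ide F4, whose 1,2-addition to 9 (an established reaction of alkynyllithiums with o-quinone monoketals) gives racemic 4-(3,5-dimethoxyphenyl)-1-[(3E)-4-(3,5-dimethoxyphenyl)but-3-en-1-yn-1-yl]-2,6,6-trimethoxy-3-(3,4,5-trimethoxyphenyl)cyclohexa-2,4-dien-1-ol F5. Preparative supercritical-fluid chromatography on a chiral stationary phase separates it; the (1S) enantiomer is 15, where the route is rejoined, and the (1R) enantiomer of 15 F6 is set aside.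

Step 11. An electron-rich aryl ring may add in Friedel–Crafts fashion to the Lewis-acid-activated dienone of ring B, HBr may add to the diene, or ether cleavage may stay incomplete. The fallback changes the order of events and sets out from 16, isolated by stopping step 10 after the gold stage. BBr3 (CH2Cl2, −78 → 0 °C, aqueous work-up) should cleave the seven aryl methyl ethers and the bridging ketal while the ring B enone does not yet exist, giving (1R,5S)-4-(3,5-dihydroxyphenyl)-6-[(E)-2-(3,5-dihydroxyphenyl)ethenyl]-1-hydroxy-3-(3,4,5-trihydroxyphenyl)bicyclo[3.2.1]octa-3,6-diene-2,8-dione F7. Sc(OTf)3 (MeCN/H2O, 40 °C) should then effect the α-ketol ring contraction directly to 19, where the route is rejoined.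

**Further compounds**

F1 | step 10 | (2R)-5-(3,5-dimethoxyphenyl)-2-[(3E)-4-(3,5-dimethoxyphenyl)but-3-en-1-yn-1-yl]-2-hydroxy-4-(3,4,5-trimethoxyphenyl)cyclohex-4-ene-1,3-dione | O=C1C(c2cc(OC)c(OC)c(OC)c2)=C(c2cc(OC)cc(OC)c2)CC(=O)[C@]1(O)C#C/C=C/c1cc(OC)cc(OC)c1
F2 | step 10 | (6R)-3-(3,5-dimethoxyphenyl)-6-[(3E)-4-(3,5-dimethoxyphenyl)but-3-en-1-yn-1-yl]-2-(3,4,5-trimethoxyphenyl)-5,6-bis(trimethylsilyloxy)cyclohexa-2,4-dien-1-one | O=C1C(c2cc(OC)c(OC)c(OC)c2)=C(c2cc(OC)cc(OC)c2)C=C(O[Si](C)(C)C)[C@]1(O[Si](C)(C)C)C#C/C=C/c1cc(OC)cc(OC)c1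
F3 | step 10 | (1R,5S)-4-(3,5-dimethoxyphenyl)-6-[(E)-2-(3,5-dimethoxyphenyl)ethenyl]-3-(3,4,5-trimethoxyphenyl)-1-(trimethylsilyloxy)bicyclo[3.2.1]octa-3,6-diene-2,8-dione | C[Si](C)(C)O[C@@]12C=C(/C=C/c3cc(OC)cc(OC)c3)[C@@H](C(c3cc(OC)cc(OC)c3)=C(c3cc(OC)c(OC)c(OC)c3)C1=O)C2=O
F4 | step 9 | lithium (3E)-4-(3,5-dimethoxyphenyl)but-3-en-1-yn-1-ide | [Li]C#C/C=C/c1cc(OC)cc(OC)c1
F5 | step 9 | racemic 4-(3,5-dimethoxyphenyl)-1-[(3E)-4-(3,5-dimethoxyphenyl)but-3-en-1-yn-1-yl]-2,6,6-trimethoxy-3-(3,4,5-trimethoxyphenyl)cyclohexa-2,4-dien-1-ol | COC1=C(c2cc(OC)c(OC)c(OC)c2)C(c2cc(OC)cc(OC)c2)=CC(OC)(OC)C1(O)C#C/C=C/c1cc(OC)cc(OC)c1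
F6 | step 9 | (1R)-4-(3,5-dimethoxyphenyl)-1-[(3E)-4-(3,5-dimethoxyphenyl)but-3-en-1-yn-1-yl]-2,6,6-trimethoxy-3-(3,4,5-trimethoxyphenyl)cyclohexa-2,4-dien-1-ol | COC1=C(c2cc(OC)c(OC)c(OC)c2)C(c2cc(OC)cc(OC)c2)=CC(OC)(OC)[C@@]1(O)C#C/C=C/c1cc(OC)cc(OC)c1
F7 | step 11 | (1R,5S)-4-(3,5-dihydroxyphenyl)-6-[(E)-2-(3,5-dihydroxyphenyl)ethenyl]-1-hydroxy-3-(3,4,5-trihydroxyphenyl)bicyclo[3.2.1]octa-3,6-diene-2,8-dione | O[C@@]12C=C(/C=C/c3cc(O)cc(O)c3)[C@@H](C(c3cc(O)cc(O)c3)=C(c3cc(O)c(O)c(O)c3)C1=O)C2=O
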